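**Strategy.** Everything rests on closing ring C of the lower (epiafzelechin) unit last, across C4–C4a and C2–C3, on an upper flavan that already carries ring A as a 4-aryl group. The precursor is an O,S-acetal joining O1 to the future C2 and ring B. A silver salt turns it into an aryloxycarbenium ion, which a symmetrical enediol bis-silyl ether converts in one operation into the pyran ring (C2–C3, then Friedel–Crafts C4–C4a). The step exploits ring A: with the upper unit para to O1 (at C6), C4a and C8 are equivalent and both flanked by two oxygens, so only the 4→6 isomer can form. Oxidation and a dynamic kinetic reduction then set C2 and C3.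

Key step: step 9

Assumption: purchased (S)-liquiritigenin is taken to be of high enantiomeric purity; it is the only source of the upper-unit configuration.

Step 1
Reactants: 1 (S)-liquiritigenin
Product: 2 (2S)-7-(benzyloxy)-2-[4-(benzyloxy)phenyl]chroman-4-one
Conditions: BnOH, PPh3, DIAD, THF, 0 °C → rt
Reagents that add atoms: benzyl alcohol, OCc1ccccc1
Why: Mitsunobu etherification of both phenols under non-basic conditions, which avoids the base-induced flavanone–chalcone equilibrium that would racemise C2; no new stereocentre.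

Step 2
Reactants: 3 3,5-bis(benzyloxy)phenol
Product: 4 [3,5-bis(benzyloxy)phenoxy]triisopropylsilane
Conditions: TIPSCl, imidazole, DMF, rt
Reagents that add atoms: chlorotriisopropylsilane, CC(C)[Si](Cl)(C(C)C)C(C)C
Why: Standard silylation of the phenol; the bulky silyloxy group neither directs nor tolerates metalation next to it, so the position between the two benzyloxy groups is left as the lithiation site.

Step 3
Reactants: 4 [3,5-bis(benzyloxy)phenoxy]triisopropylsilane; 2 (2S)-7-(benzyloxy)-2-[4-(benzyloxy)phenyl]chroman-4-one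
Product: 7 (2S,4RS)-7-(benzyloxy)-2-[4-(benzyloxy)phenyl]-4-{2,6-bis(benzyloxy)-4-[(triisopropylsilyl)oxy]phenyl}chroman-4-ol, via aryllithium 5 (not isolated), via aryldichlorocerium 6 (not isolated)
Conditions: n-BuLi, THF, 0 °C; CeCl3, −78 °C; then 2, −78 °C; aq. NH4Cl
Reagents that add atoms: none
Why: Directed ortho-lithiation between the two benzyloxy groups, transmetalation to the weakly basic organocerium reagent and 1,2-addition to the enolisable ketone; the new C4 carbinol centre is not controlled and is removed in step 4.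

Step 4
Reactants: 7 (2S,4RS)-7-(benzyloxy)-2-[4-(benzyloxy)phenyl]-4-{2,6-bis(benzyloxy)-4-[(triisopropylsilyl)oxy]phenyl}chroman-4-ol
Product: 8 (2S,4S)-7-(benzyloxy)-2-[4-(benzyloxy)phenyl]-4-{2,6-bis(benzyloxy)-4-[(triisopropylsilyl)oxy]phenyl}chromane
Conditions: Et3SiH, CF3CO2H, CH2Cl2, −40 → 0 °C
Reagents that add atoms: none
Why: Ionic hydrogenation of the tertiary dibenzylic alcohol; hydride should add pseudo-axially to the C4 cation of the half-chair that has the 2-aryl group equatorial, that is cis to H-2, which places the two aryl groups cis (4S).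

Step 5
Reactants: 8 (2S,4S)-7-(benzyloxy)-2-[4-(benzyloxy)phenyl]-4-{2,6-bis(benzyloxy)-4-[(triisopropylsilyl)oxy]phenyl}chromane
Product: 9 3,5-bis(benzyloxy)-4-{(2S,4S)-7-(benzyloxy)-2-[4-(benzyloxy)phenyl]chroman-4-yl}phenol
Conditions: Bu4NF, THF, 0 °C; aq. NH4Cl
Reagents that add atoms: none
Why: Fluoride cleavage of the aryl silyl ether frees the one phenol that becomes O1 of the lower unit; no stereocentre is touched.

Step 6
Reactants: 10 4-(benzyloxy)benzyl chloride
Product: 11 4-(benzyloxy)benzyl phenyl sulfide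
Conditions: PhSH, K2CO3, DMF, rt
Reagents that add atoms: thiophenol, Sc1ccccc1
Why: SN2 displacement of the benzylic chloride by thiophenolate (thioether synthesis).

Step 7
Reactants: 11 4-(benzyloxy)benzyl phenyl sulfide; 9 3,5-bis(benzyloxy)-4-{(2S,4S)-7-(benzyloxy)-2-[4-(benzyloxy)phenyl]chroman-4-yl}phenol
Product: 13 (2S,4S)-7-(benzyloxy)-2-[4-(benzyloxy)phenyl]-4-[2,6-bis(benzyloxy)-4-{[4-(benzyloxy)phenyl](phenylthio)methoxy}phenyl]chromane (both epimers at the acetal carbon), via α-chloro sulfide 12 (not isolated)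
Conditions: 11, SO2Cl2, CH2Cl2, −78 → 0 °C, evaporate; then 9, Cs2CO3, DMF, 0 °C
Reagents that add atoms: none
Why: α-Chlorination of the benzylic sulfide through its chlorosulfonium ion, then O-alkylation of the cesium phenoxide by the α-chloro sulfide (the reaction type of methylthiomethyl ether formation); the acetal centre is uncontrolled and is lost on ionisation in step 9.

Step 8
Reactants: 14 glycolaldehyde dimer (1,4-dioxane-2,5-diol)
Product: 15 (Z)-1,2-bis(trimethylsilyloxy)ethene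
Conditions: Me3SiCl, Et3N, DMF, rt → 50 °C; distillation
Reagents that add atoms: chlorotrimethylsilane, C[Si](C)(C)Cl
Why: The amine opens the hemiacetal dimer to glycolaldehyde, whose hydroxyl and enol oxygens are silylated (enol silane formation); the alkene geometry is of no consequence later.

Step 9
Reactants: 13 (2S,4S)-7-(benzyloxy)-2-[4-(benzyloxy)phenyl]-4-[2,6-bis(benzyloxy)-4-{[4-(benzyloxy)phenyl](phenylthio)methoxy}phenyl]chromane; 15 (Z)-1,2-bis(trimethylsilyloxy)ethene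
Product: 19 5,7-bis(benzyloxy)-2-[4-(benzyloxy)phenyl]-6-{(2S,4S)-7-(benzyloxy)-2-[4-(benzyloxy)phenyl]chroman-4-yl}chroman-3-ol (mixture of the lower-unit C2/C3 stereoisomers), via aryloxycarbenium triflate 16 (not isolated), via 3,4-bis(trimethylsilyloxy)flavan 17 (not isolated), via 3-(trimethylsilyloxy)flavan 18 (not isolated)
Conditions: AgOTf, 2,6-di-tert-butyl-4-methylpyridine, 4 Å MS, CH2Cl2, −78 °C; then Et3SiH (excess), Me3SiOTf (cat.), −78 → −30 °C; then K2CO3, MeOH, 0 °C
Reagents that add atoms: none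
Why: Proposed new method: AgOTf abstracts thiophenolate from the O,S-acetal to give the aryloxycarbenium ion 16 (a cationic 2-oxadiene C4a=C8a–O1=C2); the enol ether carbon of 15 adds to C2 (C2–C3 bond) and the silyl-oxocarbenium ion thus created at C4 is attacked by C4a, which lies between O1 and O5 (C4–C4a bond), after which Et3SiH and catalytic silyl triflate remove the benzylic C4 silyloxy group by ionic hydrogenation. The closest known reactions are the Lewis-acid-promoted intermolecular oxa-Povarov reaction of aryl oxocarbenium ions and alkenes, the Mukaiyama addition of α-oxygenated enol silanes to oxocarbenium ions and the reductive Friedel–Crafts alkylation of electron-rich arenes by aldehydes and Et3SiH. Ring C closes in a 6-exo-trig Friedel–Crafts attack of the arene on the C4 oxocarbenium carbon. The new centres C2 and C3 form without control (the upper unit is too remote) and need none, because step 10 erases C3 and makes C2 epimerisable and step 11 sets both. The step needs ionisation at sulfur and not at the aryl oxygen (secured by the soft silver salt), oxygen on C3 and not on C4 (secured by the symmetrical dienophile) and closure at C4a and not at C8 (the two carbons are homotopic because the upper unit sits para to O1, so only the 4→6 skeleton can result).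

Step 10
Reactants: 19 5,7-bis(benzyloxy)-2-[4-(benzyloxy)phenyl]-6-{(2S,4S)-7-(benzyloxy)-2-[4-(benzyloxy)phenyl]chroman-4-yl}chroman-3-ol (stereoisomer mixture)
Product: 20 5,7-bis(benzyloxy)-2-[4-(benzyloxy)phenyl]-6-{(2S,4S)-7-(benzyloxy)-2-[4-(benzyloxy)phenyl]chroman-4-yl}chroman-3-one (C2 epimers)
Conditions: Dess–Martin periodinane, NaHCO3, CH2Cl2, 0 °C → rt; used at once under argon
Reagents that add atoms: none
Why: Dess–Martin oxidation of the secondary alcohol, tolerated by benzyl ethers; it removes the C3 centre and makes C2 epimerisable, so all stereoisomers of 19 converge on one ketone.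

Step 11
Reactants: 20 5,7-bis(benzyloxy)-2-[4-(benzyloxy)phenyl]-6-{(2S,4S)-7-(benzyloxy)-2-[4-(benzyloxy)phenyl]chroman-4-yl}chroman-3-one
Product: 21 (2R,3R)-5,7-bis(benzyloxy)-2-[4-(benzyloxy)phenyl]-6-{(2S,4S)-7-(benzyloxy)-2-[4-(benzyloxy)phenyl]chroman-4-yl}chroman-3-ol
Conditions: RuCl[(R,R)-TsDPEN](p-cymene) (cat.), HCO2H/Et3N (5:2), DMF, 35 °C, argon
Reagents that add atoms: none
Why: Noyori–Ikariya asymmetric transfer hydrogenation under dynamic kinetic resolution: C2–H (α to the ketone, benzylic, α-aryloxy) epimerises through the enol in the amine buffer while the (R,R) catalyst should deliver hydride to the Si face of C3 of the (2R) epimer, anti to the 2-aryl group, to give the 2,3-cis (2R,3R) alcohol, the outcome type known for α-aryl and α-aryloxy cyclic ketones (the aryloxy-bearing α-carbon is taken to occupy the site of the aryl group in the usual acetophenone model).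

Step 12
Reactants: 21 (2R,3R)-5,7-bis(benzyloxy)-2-[4-(benzyloxy)phenyl]-6-{(2S,4S)-7-(benzyloxy)-2-[4-(benzyloxy)phenyl]chroman-4-yl}chroman-3-ol
Product: 22 (2R,3R)-2-(4-hydroxyphenyl)-6-[(2S,4S)-7-hydroxy-2-(4-hydroxyphenyl)chroman-4-yl]chromane-3,5,7-triol (CNP0167324.1)
Conditions: H2 (1 atm), Pd(OH)2/C, THF/MeOH, rt
Reagents that add atoms: none
Why: Hydrogenolysis of the five aryl benzyl ethers under the mild conditions used for benzylated flavan-3-ols, which leave the ring C–O bonds and all four stereocentres intact.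

**Compound list**

1 | (S)-liquiritigenin, (2S)-7-hydroxy-2-(4-hydroxyphenyl)chroman-4-one | Oc1ccc([C@@H]2CC(=O)c3ccc(O)cc3O2)cc1 | starting material
2 | (2S)-7-(benzyloxy)-2-[4-(benzyloxy)phenyl]chroman-4-one | O(Cc5ccccc5)c1ccc([C@@H]2CC(=O)c3ccc(OCc5ccccc5)cc3O2)cc1 | intermediate
3 | 3,5-bis(benzyloxy)phenol | Oc1cc(OCc2ccccc2)cc(OCc2ccccc2)c1 | starting material
4 | [3,5-bis(benzyloxy)phenoxy]triisopropylsilane | CC(C)[Si](Oc1cc(OCc2ccccc2)cc(OCc2ccccc2)c1)(C(C)C)C(C)C | intermediate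
5 | {2,6-bis(benzyloxy)-4-[(triisopropylsilyl)oxy]phenyl}lithium | [Li]c1c(OCc2ccccc2)cc(O[Si](C(C)C)(C(C)C)C(C)C)cc1OCc1ccccc1 | intermediate
6 | {2,6-bis(benzyloxy)-4-[(triisopropylsilyl)oxy]phenyl}cerium dichloride | Cl[Ce](Cl)c1c(OCc2ccccc2)cc(O[Si](C(C)C)(C(C)C)C(C)C)cc1OCc1ccccc1 | intermediate
7 | (2S,4RS)-7-(benzyloxy)-2-[4-(benzyloxy)phenyl]-4-{2,6-bis(benzyloxy)-4-[(triisopropylsilyl)oxy]phenyl}chroman-4-ol | O(Cc5ccccc5)c1ccc([C@@H]2CC(O)(c3c(OCc5ccccc5)cc(O[Si](C(C)C)(C(C)C)C(C)C)cc3OCc5ccccc5)c3ccc(OCc5ccccc5)cc3O2)cc1 | intermediate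
8 | (2S,4S)-7-(benzyloxy)-2-[4-(benzyloxy)phenyl]-4-{2,6-bis(benzyloxy)-4-[(triisopropylsilyl)oxy]phenyl}chromane | O(Cc5ccccc5)c1ccc([C@@H]2C[C@H](c3c(OCc5ccccc5)cc(O[Si](C(C)C)(C(C)C)C(C)C)cc3OCc5ccccc5)c3ccc(OCc5ccccc5)cc3O2)cc1 | intermediate
9 | 3,5-bis(benzyloxy)-4-{(2S,4S)-7-(benzyloxy)-2-[4-(benzyloxy)phenyl]chroman-4-yl}phenol | O(Cc5ccccc5)c1ccc([C@@H]2C[C@H](c3c(OCc5ccccc5)cc(O)cc3OCc5ccccc5)c3ccc(OCc5ccccc5)cc3O2)cc1 | intermediate
10 | 4-(benzyloxy)benzyl chloride | ClCc1ccc(OCc2ccccc2)cc1 | starting material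
11 | 4-(benzyloxy)benzyl phenyl sulfide | c1ccc(SCc2ccc(OCc3ccccc3)cc2)cc1 | intermediate
12 | [4-(benzyloxy)phenyl](chloro)methyl phenyl sulfide (racemic) | ClC(Sc1ccccc1)c1ccc(OCc2ccccc2)cc1 | intermediate
13 | (2S,4S)-7-(benzyloxy)-2-[4-(benzyloxy)phenyl]-4-[2,6-bis(benzyloxy)-4-{[4-(benzyloxy)phenyl](phenylthio)methoxy}phenyl]chromane (acetal epimers) | O(Cc5ccccc5)c1ccc([C@@H]2C[C@H](c3c(OCc5ccccc5)cc(OC(Sc5ccccc5)c5ccc(OCc6ccccc6)cc5)cc3OCc5ccccc5)c3ccc(OCc5ccccc5)cc3O2)cc1 | intermediate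
14 | glycolaldehyde dimer (1,4-dioxane-2,5-diol) | OC1COC(O)CO1 | starting material
15 | (Z)-1,2-bis(trimethylsilyloxy)ethene | C[Si](C)(C)O/C=C\O[Si](C)(C)C | intermediate
16 | aryloxycarbenium triflate derived from 13 by loss of thiophenolate | O(Cc5ccccc5)c1ccc([C@@H]2C[C@H](c3c(OCc5ccccc5)cc([O+]=Cc5ccc(OCc6ccccc6)cc5)cc3OCc5ccccc5)c3ccc(OCc5ccccc5)cc3O2)cc1.[O-]S(=O)(=O)C(F)(F)F | intermediate
17 | 5,7-bis(benzyloxy)-2-[4-(benzyloxy)phenyl]-6-{(2S,4S)-7-(benzyloxy)-2-[4-(benzyloxy)phenyl]chroman-4-yl}-3,4-bis(trimethylsilyloxy)chromane (stereoisomer mixture in the lower unit) | O(Cc5ccccc5)c1ccc([C@@H]2C[C@H](c3c(OCc5ccccc5)cc4c(c3OCc5ccccc5)C(O[Si](C)(C)C)C(O[Si](C)(C)C)C(c3ccc(OCc5ccccc5)cc3)O4)c3ccc(OCc5ccccc5)cc3O2)cc1 | intermediate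
18 | 5,7-bis(benzyloxy)-2-[4-(benzyloxy)phenyl]-6-{(2S,4S)-7-(benzyloxy)-2-[4-(benzyloxy)phenyl]chroman-4-yl}-3-(trimethylsilyloxy)chromane (stereoisomer mixture in the lower unit) | O(Cc5ccccc5)c1ccc([C@@H]2C[C@H](c3c(OCc5ccccc5)cc4c(c3OCc5ccccc5)CC(O[Si](C)(C)C)C(c3ccc(OCc5ccccc5)cc3)O4)c3ccc(OCc5ccccc5)cc3O2)cc1 | intermediate
19 | 5,7-bis(benzyloxy)-2-[4-(benzyloxy)phenyl]-6-{(2S,4S)-7-(benzyloxy)-2-[4-(benzyloxy)phenyl]chroman-4-yl}chroman-3-ol (stereoisomer mixture in the lower unit) | O(Cc5ccccc5)c1ccc([C@@H]2C[C@H](c3c(OCc5ccccc5)cc4c(c3OCc5ccccc5)CC(O)C(c3ccc(OCc5ccccc5)cc3)O4)c3ccc(OCc5ccccc5)cc3O2)cc1 | intermediate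
20 | 5,7-bis(benzyloxy)-2-[4-(benzyloxy)phenyl]-6-{(2S,4S)-7-(benzyloxy)-2-[4-(benzyloxy)phenyl]chroman-4-yl}chroman-3-one (C2 epimers) | O(Cc5ccccc5)c1ccc([C@@H]2C[C@H](c3c(OCc5ccccc5)cc4c(c3OCc5ccccc5)CC(=O)C(c3ccc(OCc5ccccc5)cc3)O4)c3ccc(OCc5ccccc5)cc3O2)cc1 | intermediate
21 | (2R,3R)-5,7-bis(benzyloxy)-2-[4-(benzyloxy)phenyl]-6-{(2S,4S)-7-(benzyloxy)-2-[4-(benzyloxy)phenyl]chroman-4-yl}chroman-3-ol | O(Cc5ccccc5)c1ccc([C@@H]2C[C@H](c3c(OCc5ccccc5)cc4c(c3OCc5ccccc5)C[C@@H](O)[C@@H](c3ccc(OCc5ccccc5)cc3)O4)c3ccc(OCc5ccccc5)cc3O2)cc1 | intermediate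
22 | (2R,3R)-2-(4-hydroxyphenyl)-6-[(2S,4S)-7-hydroxy-2-(4-hydroxyphenyl)chroman-4-yl]chromane-3,5,7-triol | Oc1ccc([C@@H]2C[C@H](c3c(O)cc4c(c3O)C[C@@H](O)[C@@H](c3ccc(O)cc3)O4)c3ccc(O)cc3O2)cc1 | target

**Total step count:** 12
**Longest linear sequence:** 9 steps (steps 1, 3, 4, 5, 7, 9, 10, 11, 12)

**Steps most likely to fail**

Step 9 (Proposed new method). The C4 silyloxy group may ionise before reduction, and the C4 cation may then be captured by remaining enol ether or by C8 of a second molecule (oligomerisation); the aryloxycarbenium ion may also be attacked intermolecularly by an arene before the enol ether reaches it. The fallback uses known chemistry, sets out from phenol 9 and comes back at 21, so that steps 10 and 11 are not needed. Racemic 1-[4-(benzyloxy)phenyl]prop-2-en-1-ol F1 (from 4-(benzyloxy)benzaldehyde and vinylmagnesium bromide) would be resolved by Sharpless kinetic-resolution epoxidation (Ti(OiPr)4, diisopropyl tartrate, t-BuOOH) to the anti epoxy alcohol (S)-[4-(benzyloxy)phenyl][(R)-oxiran-2-yl]methanol F2. Mitsunobu etherification of 9 by F2 (PPh3, DIAD; inversion at the benzylic carbon) would give the aryl ether (2S,4S)-7-(benzyloxy)-2-[4-(benzyloxy)phenyl]-4-[2,6-bis(benzyloxy)-4-{(R)-[4-(benzyloxy)phenyl][(R)-oxiran-2-yl]methoxy}phenyl]chromane F3. An AuCl3/AgOTf-catalysed 6-exo epoxide–arene cyclisation at the terminal epoxide carbon would then close ring C and give 21 with both lower-unit centres taken from F2.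

Step 11. Epimerisation at C2 may be slow relative to reduction, or the catalyst may discriminate the carbonyl faces poorly, so that the alcohol is formed as a mixture of lower-unit diastereomers. The fallback sets out from ketone 20 and comes back at 21. Substrate-controlled reduction by LiBH(s-Bu)3 in THF at −78 °C should add hydride anti to the 2-aryl group of both C2 epimers and give the two 2,3-cis alcohols, 21 and its lower-unit diastereomer (2S,3S)-5,7-bis(benzyloxy)-2-[4-(benzyloxy)phenyl]-6-{(2S,4S)-7-(benzyloxy)-2-[4-(benzyloxy)phenyl]chroman-4-yl}chroman-3-ol F4. They are diastereomers because the upper unit is enantiopure, so they can be separated by chromatography, and F4 would be returned to 20 by Dess–Martin oxidation and base equilibration at C2.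

Step 3. The hindered aryl-metal may act as a base, enolising the flavanone with ring opening to the chalcone and loss of the C2 configuration. The fallback sets out from 2 and 4 and comes back at 8. Ketone 2 would be converted without an enolate (Tf2O, 2,6-di-tert-butyl-4-methylpyridine) into the enol triflate (2S)-7-(benzyloxy)-2-[4-(benzyloxy)phenyl]-2H-chromen-4-yl trifluoromethanesulfonate F5. Lithiated 4 would be quenched by B(OMe)3 to give {2,6-bis(benzyloxy)-4-[(triisopropylsilyl)oxy]phenyl}boronic acid F6. Suzuki–Miyaura coupling (Pd(OAc)2, SPhos, K3PO4) would give the 4-aryl-2H-chromene (2S)-7-(benzyloxy)-2-[4-(benzyloxy)phenyl]-4-{2,6-bis(benzyloxy)-4-[(triisopropylsilyl)oxy]phenyl}-2H-chromene F7, and ionic hydrogenation (Et3SiH, CF3CO2H) through the same C4 cation as in step 4 would give 8.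

**Further compounds**

F1 | step 9 | rac-1-[4-(benzyloxy)phenyl]prop-2-en-1-ol | OC(C=C)c1ccc(OCc2ccccc2)cc1
F2 | step 9 | (S)-[4-(benzyloxy)phenyl][(R)-oxiran-2-yl]methanol | O[C@@H](c1ccc(OCc2ccccc2)cc1)[C@H]1CO1
F3 | step 9 | (2S,4S)-7-(benzyloxy)-2-[4-(benzyloxy)phenyl]-4-[2,6-bis(benzyloxy)-4-{(R)-[4-(benzyloxy)phenyl][(R)-oxiran-2-yl]methoxy}phenyl]chromane | O(Cc5ccccc5)c1ccc([C@@H]2C[C@H](c3c(OCc5ccccc5)cc(O[C@H](c5ccc(OCc6ccccc6)cc5)[C@H]5CO5)cc3OCc5ccccc5)c3ccc(OCc5ccccc5)cc3O2)cc1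
F4 | step 11 | (2S,3S)-5,7-bis(benzyloxy)-2-[4-(benzyloxy)phenyl]-6-{(2S,4S)-7-(benzyloxy)-2-[4-(benzyloxy)phenyl]chroman-4-yl}chroman-3-ol | O(Cc5ccccc5)c1ccc([C@@H]2C[C@H](c3c(OCc5ccccc5)cc4c(c3OCc5ccccc5)C[C@H](O)[C@H](c3ccc(OCc5ccccc5)cc3)O4)c3ccc(OCc5ccccc5)cc3O2)cc1
F5 | step 3 | (2S)-7-(benzyloxy)-2-[4-(benzyloxy)phenyl]-2H-chromen-4-yl trifluoromethanesulfonate | O(Cc5ccccc5)c1ccc([C@@H]2C=C(OS(=O)(=O)C(F)(F)F)c3ccc(OCc5ccccc5)cc3O2)cc1
F6 | step 3 | {2,6-bis(benzyloxy)-4-[(triisopropylsilyl)oxy]phenyl}boronic acid | OB(O)c1c(OCc2ccccc2)cc(O[Si](C(C)C)(C(C)C)C(C)C)cc1OCc1ccccc1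
F7 | step 3 | (2S)-7-(benzyloxy)-2-[4-(benzyloxy)phenyl]-4-{2,6-bis(benzyloxy)-4-[(triisopropylsilyl)oxy]phenyl}-2H-chromene | O(Cc5ccccc5)c1ccc([C@@H]2C=C(c3c(OCc5ccccc5)cc(O[Si](C(C)C)(C(C)C)C(C)C)cc3OCc5ccccc5)c3ccc(OCc5ccccc5)cc3O2)cc1
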